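Readings and results come from a simulation on assumed constants; the scatter is artificial.

**A ceiling.** Left-handed product cannot pass half of the charge unless right-handed substrate turns into left-handed substrate.

- autumn: left-handed substrate 0.52 M; right-handed substrate 0.52 M; reagent 4.4 equiv; racemization catalyst 2.5 mol%; run made earlier
- flask: left-handed substrate 0.52 M; reagent 2.20 equiv; racemization catalyst 2.5 mol%; right-handed substrate 0.52 M; time 1.0 h

autumn run (percent of the left-handed substrate and right-handed substrate together charged)

| time / min | left-handed product / % | right-handed product / % |
|---|---|---|
| 1.00 | 4.7 | 0.4 |
| 3.00 | 10.3 | 0.8 |
| 6.00 | 19.4 | 3.6 |
| 8.00 | 24.9 | 4.4 |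
| 12.0 | 31.5 | 6.4 |

(each reading ± 0.5 percentage points)

* left-handed product and right-handed product together, in percent of the left-handed substrate and right-handed substrate charged together, at 1.0 h
* excess of left-handed product over right-handed product in the product at 1.0 h
* whether the exchange between left-handed substrate and right-handed substrate keeps pace with the reaction: how far the product's excess at 1.0 h gets from its value without exchange to its value with instant exchange (above 80 % keeps pace, below 20 % hardly takes part, else lags behind)

- reagent is single-handed; left-handed substrate and right-handed substrate are mirror images of each other, charged as a racemate, each of them at the stated concentration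
- the numbers in the tables scatter with a standard deviation of 0.5 percentage points
- an excess is the difference of the two amounts in percent of their sum
- an excess is below zero if the other one leads
- the handed part of reagent does not stay in what it makes, so the products of the two hands are mirror images too

**One ratio.** Suppose there is no exchange and both hands follow the same rate law. Both hands then see the same c(reagent), so the left-hand fraction remaining equals the right-hand fraction remaining raised to a fixed power, whatever the reagent does. That power is the selectivity factor s: the logarithm of the left-hand fraction over that of the right-hand fraction, each fraction being one minus twice the product reading. The autumn reading at 12.0 min gives s = 7.26.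

But that is a single reading. The reading before it gives 7.48, and a shift of 0.5 percentage points on the right-handed product moves s to 6.70. These two late readings differ by less than that shift, so we take exchange as small. Instant exchange would hold the excess at (s−1)/(s+1), which is 75.8 %.

**Our reckoning.** The last autumn reading puts the fall of right-handed substrate at 0.0114 min⁻¹, a pseudo-first-order constant. We assume first order in reagent, though no run tests this. The flask has half the reagent, so the exponent over 1.0 h is 0.342, and y comes to 60.3 %.

But reagent runs down, to about 45.2 % of its charge at that yield. Mean reagent, against the autumn run's, scales the exponent by 0.794. Our estimate for the flask becomes y 55.0 % and excess 56.7 %. We expect exchange to add little.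

**The forecast.** It gives y 60 %, excess 59 %, and exchange that lags behind. On the autumn run it says: “Fast exchange fits poorly”. Its y stands 5 points above ours.

**The flask.** It gives y 53.8 %, excess 58.4 %, and exchange that hardly takes part, at 9.9 % of the way.

    reagent + left-handed substrate → left-handed product (k = 0.0380 M⁻¹ min⁻¹)
    reagent + right-handed substrate → right-handed product (k = 0.00560 M⁻¹ min⁻¹)
    left-handed substrate + racemization catalyst ⇌ right-handed substrate + racemization catalyst, rate k3*[racemization catalyst]*[left-handed substrate] forward; the back reaction follows from the equilibrium constant (k = 1.90 M⁻¹ min⁻¹)
    racemization catalyst → spent catalyst (k = 0.0230 min⁻¹)
    2 racemization catalyst ⇌ resting dimer, settled at all times (K = 3600 M⁻¹)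

**The neighbour.** From the flask's right-handed product, 11.2 %, s gives 42.1 % left-handed product, and the flask holds 42.6 %. The flask with 3.70 equiv reagent gives y 68.6 % and excess 46.3 %. Its right-handed product, 18.4 %, gives by s 48.2 %, and it holds 50.2 %. With its 3.12 % of left-handed substrate, the left hand there totals 53.3 %, more than the half charged.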